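A leftover comes first: in the dusk run at 4.00 d, X and J together hold 48.0% of the Q charged, and the rest is unread. A rule for J must therefore rest on the pair that was read.

| setting | midnight | dusk | summer | flask |
|---|---|---|---|---|
| Q | 0.050 M | 0.075 M | 0.10 M | 0.10 M |
| L | 0.080 M | 0.080 M | 0.080 M | 0.0800 M |
| D | 10 mM | 10 mM | 10 mM | 10 mM |
| Z | 1 mM | 1 mM | 0.50 mM | 1.0 mM |
| remark | run made earlier | run made earlier | run made earlier |  |
| time |  |  |  | 3.0 d |

| run | time / d | J / % | X / % |
|---|---|---|---|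
| midnight | 0.250 | 0 | 3 |
| midnight | 0.417 | 0 | 4 |
| midnight | 0.625 | 0 | 4 |
| midnight | 1.04 | 2 | 11 |
| midnight | 1.67 | 0 | 18 |
| midnight | 2.50 | 7 | 30 |
| midnight | 4.00 | 18 | 41 |
| dusk | 0.500 | 3 | 6 |
| dusk | 1.04 | 2 | 10 |
| dusk | 1.67 | 2 | 18 |
| dusk | 2.08 | 1 | 26 |
| dusk | 2.50 | 5 | 32 |
| dusk | 3.00 | 11 | 34 |
| dusk | 4.00 | 10 | 38 |
| summer | 0.250 | 3 | 0 |
| summer | 0.500 | 0 | 3 |
| summer | 1.04 | 0 | 8 |
| summer | 2.08 | 2 | 16 |
| summer | 4.00 | 9 | 26 |

(scatter of a reading: 2 percentage points)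



- amount of J in percent of the Q charged, at 4.0 h, 20 h and 3.0 d

Take J as coming from X, with κ an effective first-order constant averaged over the run, so that J grows on average by κ·X per day. X rises roughly in a line from zero, so its mean up to time t is half its value at t. Hence J = κ·X·t/2, and κ can be reckoned from the last reading of each run:

| run | Q | Z | X | J | κ |
|---|---|---|---|---|---|
| midnight | 0.050 M | 1 mM | 41% | 18% | 0.220 d⁻¹ |
| dusk | 0.075 M | 1 mM | 38% | 10% | 0.132 d⁻¹ |
| summer | 0.10 M | 0.50 mM | 26% | 9% | 0.173 d⁻¹ |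

Each J carries a scatter of 2 percentage points, so each κ is a reading. The midnight row stands highest, and it has the lowest Q. The new flask shares its Q with summer and its Z with dusk, so those two rows are pooled. Together they give the average X-to-J constant κ = 0.148 d⁻¹.

The dusk run, with the flask's Z, supplies X: 34% at 3.00 d. My reckoning for the flask is then J = 7.55% at 3.0 d. Scaling the dusk X of 10% at 1.04 d in a line gives 0.494% at 20 h and 0.0198% at 4.0 h.

The forecast, which says “J behaves like a secondary product”, gives 0.2%, 1% and 6%.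

The flask gives 0.00597%, 0.533% and 6.98%.

    Q + D → D + G (k = 8.80 × 10⁻⁴ M⁻¹ s⁻¹)
    L + Z + G → Z + X (k = 0.0690 M⁻² s⁻¹)
    L + D + X → D + J (k = 0.00330 M⁻² s⁻¹)

At 3.00 d the flask holds Q 10.2% and G 49.9% beside X 32.9%. With that X, κ gives J = 7.30% against 6.98%. With the flask's X of 17.7% at 1.50 d, it gives 1.96% against 2.10%. With twice the Q, the simulated J is 3.85%, and κ read backward over 3.0 d asks for an X of 17.3% of that larger charge.

The readings are simulated with constants of no real substance, and the scatter is random.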